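At late times a closed flask of this kind should show one process, the loss of target to over-reaction product, and I began there. I wanted to know how long target keeps at each temperature in these flasks, where a solid reagent slowly dissolves to give the partner, which meets the substrate on the catalyst.

| setting | amber | blue | teal | Thursday's | Friday's | Wednesday's | Tuesday's |
|---|---|---|---|---|---|---|---|
| substrate | 0.0094 M | 0.021 M | 0.014 M | 0.014 M | 0.014 M | 0.014 M | 0.014 M |
| solid reagent | 0.056 M | 0.056 M | 0.056 M | 0.0560 M | 0.0560 M | 0.0560 M | 0.0560 M |
| catalyst | 0.28 mM | 0.28 mM | 0.14 mM | 0.28 mM | 0.28 mM | 0.28 mM | 0.28 mM |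
| temperature | 20 °C | 42 °C | 20 °C |  | 30 °C | 10 °C | 50 °C |
| remark | run made earlier | run made earlier | run made earlier | at 10 °C until 6.0 d, from then on at 50 °C |  |  |  |
| time |  |  |  | 8.0 d | 8.0 d | 8.0 d | 8.0 d |

| run | time / d | target / % |
|---|---|---|
| amber | 0.833 | 21 |
| amber | 1.25 | 35 |
| amber | 2.08 | 62 |
| amber | 4.00 | 88 |
| amber | 6.00 | 75 |
| amber | 10.0 | 61 |
| blue | 0.625 | 8 |
| blue | 1.04 | 14 |
| blue | 1.67 | 16 |
| blue | 2.00 | 18 |
| blue | 3.00 | 19 |
| teal | 2.08 | 38 |
| teal | 4.00 | 68 |
| teal | 6.00 | 76 |
| teal | 8.00 | 72 |
| teal | 10.0 | 62 |

(readings scatter by 2 percentage points)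

- the flask with the highest amount of target, in percent of the substrate charged ("all alike" if they lie within 1.5 percentage points) (Thursday's / Friday's / Wednesday's / Tuesday's / all alike)
- final target, as a percentage of the substrate charged, in Thursday's
- final target, as a percentage of the substrate charged, in Friday's
- final target, as a percentage of the substrate charged, in Wednesday's
- final target, as a percentage of the substrate charged, in Tuesday's

- given per volume of solution although it is solid: solid reagent
- candidate steps: target -> over-reaction product; solid reagent <-> partner; substrate + partner + catalyst -> target + catalyst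
- at the start none of the solid reagent is in solution

In the amber run, target fell from 75% at 6.00 d to 61% at 10.0 d. Reading this as dc(target)/dt = −k c(target) gave k = 0.0517 d⁻¹ at 20 °C, a half-life of 13.4 d. The early climb in amber was s = 0.00280 M d⁻¹. The teal run, with half the catalyst but more substrate, climbed at 0.00256 M d⁻¹, about the same. Two settings differed between these runs, so the match named no cause, and I carried s forward purely as a working assumption: a constant supply of target.

The bench rule of a factor 2 between 10 °C and 20 °C would have put the half-life at 26.8 d in Wednesday's flask. The blue plateau tested that rule. Assuming the same s at that temperature, and supply balancing loss, I got k = 0.702 d⁻¹ at 42 °C, a ratio of 13.6 to amber, while the rule allows 4.59, so on this assumption the rule failed. The readings gave a factor of 3.27 per such step, and with it the half-life of target at 10 °C, 43.9 d.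

Integrating the assumed constant supply against this loss gives c(target) = (s/k)(1 − exp(−kt)) until the substrate is used, reckoned at 5.00 d, then plain exponential decay. For Wednesday's flask I reckoned 91.7%. Friday's half-life of 4.10 d is shorter than the run, and at 50 °C it is 0.382 d, shorter than Thursday's last stretch.

The forecast also chose Wednesday's, with 1% for Thursday's, 27% for Friday's, 91% for Wednesday's and 0.1% for Tuesday's: “So dissolution of the solid limits the rate, with the catalytic step fast.”

The flasks gave Wednesday's as the highest: Thursday's 0.0740%, Friday's 20.2%, below the forecast, Wednesday's 92.9%, Tuesday's 0%.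

    target → over-reaction product (k = 0.00250 min⁻¹, Ea = 107 kJ mol⁻¹)
    solid reagent ⇌ partner, rate k2*(cs2 - [partner]) while solid is left; crystals form when [partner] > cs2 (solubility = 8.20 mM, k = 5.20 × 10⁻⁴ min⁻¹)
    substrate + partner + catalyst → target + catalyst, rate k3*[substrate]*[partner]*[catalyst]/(1 + ([substrate]/sat3)) (23.0 mM, k = 4400 M⁻² min⁻¹, Ea = 46.0 kJ mol⁻¹)
    (constants at 50 °C)

Wednesday's flask had not come to rest at 8.00 d. It held 92.9% target with 0.53% of the substrate left. My half-life of 43.9 d gave a survival of 32.1% up to ten times the time, which would leave 29.8%. Wednesday's flask at 80.0 d holds 36.7% target, and over-reaction product has risen from 6.56% to 63.3%.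

(The numbers in the tables are simulated with made-up constants; noise was put on by code.)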